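## The problem

The target, (1S,3S)-1-[(12Z)-16-phenylhexadec-12-en-1-yl]cyclohex-4-ene-1,3-diol (21), has one carbocycle. With the ring numbered C1 (CHOH), C2=C3, C4H2, C5 (tertiary carbinol) and C6H2, the allylic hydroxyl on C1 and the tertiary hydroxyl on C5 are cis across the C6 methylene, and both centres are S. The chain on C5 (C1' to C16', Z double bond C12'=C13', phenyl on C16') has no stereocentre; it needs one cis-selective olefination and one sp3–sp3 coupling. The hard centre is C5. Its three carbon substituents are all CH2 groups that differ only further out, so neither a reagent adding to a C5 ketone nor a catalyst can easily tell them apart, and C1 is too far away (1,3) to relay to it reliably. Once C5 is fixed, C1 can be corrected, because a secondary allylic carbinol can be inverted. The end of the synthesis must be gentle: the allylic alcohol ionises easily, loss of two molecules of water would give an alkylbenzene, and the isolated Z-alkene excludes hydrogenation-based deprotection and double-bond-equilibrating conditions. The enabling feature is that C5 carries an oxygen and an exocyclic CH2 (C1'), which are the three atoms of a spiro-epoxide. The set C5(O)(C1') / C1–O / C2=C3 overlays on C1(OH)(CO2H) / C5–OH / cis-3,4-diol of (−)-quinic acid (1). Quinic acid supplies C5 in the correct absolute sense, a latent alkene in the right place, and the C1 oxygen in the epimeric (trans) orientation.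

## Retrosynthesis

Target ring numbering is used for 18–21 and quinic acid numbering for the saturated intermediates (quinic C1 = target C5, quinic C5 = target C1, quinic C3/C4 = target C3/C2).

**21 ⇒ 20 ⇒ 19 (C1–O inversion).** The C1–O bond is cut and re-formed with the opposite configuration: 21 comes from its 4-nitrobenzoate 20, and 20 from the trans-diol 19 by Mitsunobu inversion. Quinic acid can only be differentiated through its lactone, which requires the C5 oxygen cis to the carboxyl group and therefore trans to the tertiary hydroxyl; one inversion is the price. It is placed at the allylic stage because the carbinol is then activated and flanked by only one sp3 neighbour. The forward step must give direct displacement in preference to allylic transposition or ionisation.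

**19 ⇒ 18 ⇒ 17 ⇒ 16 ⇒ 15 (alkene from the cis-diol).** The C2=C3 double bond is traced to a cis-vicinal diol: 19 from silyl ether 18, 18 from cyclic thionocarbonate 17 by stereospecific syn-deoxygenation, 17 from triol 16, and 16 from acetonide 15. Elimination of a single leaving group would raise a regiochemical question (towards C2 or C4); a diol deoxygenation puts the alkene exactly where the two oxygens were. The C1 oxygen stays silylated so that 16 has only one vicinal diol. A tert-butyldiphenylsilyl ether is chosen because it must survive the aqueous acid that removes the acetonide.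

**15 ⇒ 7 + 14 (key disconnection, C1'–C2').** The chain is cut one carbon out from the ring, giving spiro-epoxide 7 and the C15 Grignard reagent 14. Cutting C5–C1' instead would mean adding the chain to a cyclohexanone with two nearly equivalent faces and a β-oxygen prone to elimination, and would create the tertiary centre with poor control. Cutting at C1'–C2' leaves the C5–O bond untouched, so the centre is inherited. All functionality goes into 7 and all chain length into 14. The forward reaction must attack the epoxide CH2 rather than the spiro carbon and must avoid Lewis-acid isomerisation of the epoxide.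

**7 ⇒ 6 ⇒ 5 ⇒ 4 ⇒ 3 ⇒ 2 ⇒ 1 (epoxide from the carboxyl carbon).** The epoxide CH2 is the former carboxyl carbon. Epoxide 7 comes from primary tosylate 6, 6 from diol 5, 5 from ester 4 by reduction, 4 from hydroxy ester 3 by silylation, 3 from acetonide lactone 2 by methanolysis, and 2 from quinic acid (1). The lactone/acetonide step differentiates all four hydroxyls in one operation, and no C–O bond at a stereocentre is broken anywhere in the sequence.

**14 ⇒ 13 ⇒ 9 + 12 ⇒ 8, 10, 11 (chain).** The Grignard reagent 14 comes from bromide 13. The Z-alkene of 13 is cut into aldehyde 9 (from bromo alcohol 8) and ylide 12 (from phosphonium salt 11, itself from bromide 10). A non-stabilised ylide with an unbranched aldehyde is the most dependable cis-olefination available, and placing the alkene four carbons from the arene keeps both partners simple.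

## Roads not taken

**Alternative 1:** The ring is cut across C3–C4 and C5–C6 into buta-1,3-diene A1 and 2-bromoacrolein A2.
- Key step: an enantioselective Diels–Alder reaction, catalysed by the triflimide salt of the N-protonated oxazaborolidine from α,α-diphenylprolinol and o-tolylboronic acid, gives (R)-1-bromocyclohex-3-ene-1-carbaldehyde A3 and fixes C5.
- Continuation: the formyl carbon becomes C1' (addition of 14, bromohydrin closure to an epoxide, hydride opening). A carbonate on the tertiary oxygen then cyclises onto the ring alkene under iodonium activation, which places the C1 oxygen cis by construction; elimination of HI and carbonate cleavage finish.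
- Merits: catalytic, no surplus oxygenation to remove, a longest sequence of about eight steps against twelve, and the cis-1,3 relationship set by a tether instead of an inversion. In both step count and the way C1 is set, this road is better than the chosen one.
- Weak points: the enantiopurity of C5 rests on a low-temperature reaction of a gaseous diene with a labile dienophile. A carbonate must be made on a hindered tertiary homoallylic alcohol. The halocyclisation must choose between the two alkene carbons (six- against seven-membered carbonate).
- Comparison: the chosen plan sets against this a C5 of guaranteed configuration and a sequence with no regiochemical choice in the ring oxygenation.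

**Alternative 2:** The ring is cut at C4–C5, back to the acyclic β-(4-methoxybenzyloxy) ketone A4 that carries a 1-silylallyl unit.
- Key step: SnCl4 chelates the C5 carbonyl oxygen and the C1 ether oxygen, the terminal alkene carbon C4 attacks C5, and silicon leaves from C2 (intramolecular allylsilane addition). This gives the C1 4-methoxybenzyl ether of the target, A5, forming the ring, the C2=C3 alkene and the tertiary centre at once under 1,3-control from C1.
- Merits: highly convergent; only one deprotection follows the cyclisation, which the chosen plan cannot match.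
- Weak points: in A4 the C1 ether oxygen is β to silicon, so Lewis-acid activation also opens a Peterson-type elimination to a 1,3-diene. A 4-methoxybenzyl ether has limited tolerance to SnCl4. A ketone is a sluggish electrophile for an allylsilane. The cis/trans outcome depends on one chelated chair being clearly preferred. A4 itself needs two adjacent stereocentres made by asymmetric synthesis.
- Comparison: the chosen plan has no stereoselective C–C bond formation and no step in which the substrate carries its own decomposition channel.

**Alternative 3:** The C5–O bond is traced to a C5–B bond and the ring to 3-[(12Z)-16-phenylhexadec-12-en-1-yl]cyclohex-2-en-1-one A6, available in one addition–transposition step from 14.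
- Key step: a chiral bisphosphine complex of monovalent copper (CuCl, NaOtBu, 2,3-bis(tert-butylmethylphosphino)quinoxaline, MeOH) transfers boron from B2pin2 to the β-carbon and gives the tertiary boronate A7. Oxidation with retention gives the carbinol.
- Merits: this is the shortest route to the tertiary centre, and catalytic; in that respect it is better than the chosen plan.
- Weak points: the β-hydroxy ketone must be desaturated regioselectively on the side away from the carbinol, while base invites retro-aldol cleavage or β-elimination. The 1,2-reduction must then give the cis-1,3-diol, although the preferred conformer (chain equatorial, hydroxyl axial) with axial hydride delivery points to the trans isomer. The catalyst must also distinguish a ring CH2 from a long n-alkyl group.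
- Comparison: three selectivity problems fall at the end, where material is most valuable. The chosen plan has a single stereochemical correction, made by a reaction with a predictable outcome.

Key step: step 10

Remark on the chemistry: 11-bromoundecan-1-ol and (4-bromobutyl)benzene are taken as commercial. In 2–7 and 15–17 the four ring stereocentres have the configuration of (−)-quinic acid and are described by quinic acid numbering.

## Route

Step 1
Reactants: 1 (−)-quinic acid
Product: 2 quinic acid 3,4-acetonide 1,5-lactone
Conditions: 2,2-dimethoxypropane, p-TsOH·H2O (cat.), acetone, reflux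
Reagents that add atoms: 2,2-dimethoxypropane, COC(C)(C)OC
Why: Acid-catalysed transacetalisation puts the isopropylidene group on the only cis-vicinal diol (O3/O4) and the carboxyl group lactonises onto the cis-disposed O5; no stereocentre is touched.

Step 2
Reactants: 2 quinic acid 3,4-acetonide 1,5-lactone
Product: 3 methyl 3,4-O-isopropylidenequinate
Conditions: NaOMe (cat.), MeOH, 0 °C → rt; AcOH quench
Reagents that add atoms: methanol, CO
Why: Methoxide-catalysed lactone methanolysis (transesterification) opens the strained bicyclic lactone; the hydroxy ester is silylated without delay so that it cannot relactonise.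

Step 3
Reactants: 3 methyl 3,4-O-isopropylidenequinate
Product: 4 methyl 5-O-(tert-butyldiphenylsilyl)-3,4-O-isopropylidenequinate
Conditions: tert-butyl(chloro)diphenylsilane, imidazole, 4-(dimethylamino)pyridine (cat.), DMF, rt → 40 °C
Reagents that add atoms: tert-butyl(chloro)diphenylsilane, CC(C)(C)[Si](Cl)(c1ccccc1)c1ccccc1
Why: Imidazole-promoted silyl ether formation; the secondary 5-OH reacts while the tertiary α-hydroxy-ester OH is too hindered, and this silyl group is chosen because it must outlast the aqueous acid of step 11.

Step 4
Reactants: 4 methyl 5-O-(tert-butyldiphenylsilyl)-3,4-O-isopropylidenequinate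
Product: 5 primary/tertiary 1,2-diol (ester reduced to CH2OH; 3,4-acetonide; 5-O-TBDPS)
Conditions: LiAlH4, THF, 0 °C; Fieser work-up
Reagents that add atoms: none
Why: Hydride reduction of an ester to the primary alcohol; acetonide and silyl ether are inert to LiAlH4 at 0 °C.

Step 5
Reactants: 5 primary/tertiary 1,2-diol
Product: 7 spiro-epoxide (3,4-acetonide; 5-O-TBDPS), via primary tosylate 6 (not isolated)
Conditions: TsCl, Et3N, 4-(dimethylamino)pyridine (cat.), CH2Cl2, 0 °C → rt; then K2CO3, MeOH, rt
Reagents that add atoms: 4-methylbenzenesulfonyl chloride, Cc1ccc(cc1)S(Cl)(=O)=O (its atoms are carried by 6 and leave again on closure)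
Why: Selective sulfonylation of the primary hydroxyl, then intramolecular Williamson etherification (3-exo-tet) by the tertiary alkoxide; the tertiary C–O bond is never broken, so the spiro carbon keeps the quinic acid configuration.

Step 6
Reactants: 8 11-bromoundecan-1-ol
Product: 9 11-bromoundecanal
Conditions: 2,2,6,6-tetramethylpiperidin-1-oxyl (TEMPO, cat.), PhI(OAc)2, CH2Cl2, rt
Reagents that add atoms: none
Why: Nitroxyl-catalysed (oxoammonium) oxidation stops at the aldehyde and leaves the primary bromide alone.

Step 7
Reactants: 10 (4-bromobutyl)benzene
Product: 11 triphenyl(4-phenylbutyl)phosphonium bromide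
Conditions: PPh3, MeCN, reflux
Reagents that add atoms: triphenylphosphine, c1ccc(cc1)P(c1ccccc1)c1ccccc1
Why: SN2 quaternisation of triphenylphosphine by a primary bromide.

Step 8
Reactants: 11 triphenyl(4-phenylbutyl)phosphonium bromide; 9 11-bromoundecanal
Product: 13 (Z)-(15-bromopentadec-4-en-1-yl)benzene, via triphenyl(4-phenylbutylidene)phosphorane 12 (not isolated)
Conditions: NaN(SiMe3)2, THF, 0 °C; then 9, −78 °C → rt
Reagents that add atoms: none
Why: Wittig olefination of a non-stabilised ylide under lithium-free conditions; kinetically controlled cis-oxaphosphetane formation gives the Z-alkene, and at −78 °C carbonyl addition is far faster than alkylation of the ylide by the remote primary bromide.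

Step 9
Reactants: 13 (Z)-(15-bromopentadec-4-en-1-yl)benzene
Product: 14 [(11Z)-15-phenylpentadec-11-en-1-yl]magnesium bromide (THF solution, titrated, used directly)
Conditions: Mg turnings (I2-activated), THF, 45 °C, slow addition of 13
Reagents that add atoms: magnesium, [Mg]
Why: Grignard formation by insertion of magnesium into the primary C–Br bond; the isolated Z-alkene is remote, and slow addition to excess metal limits Wurtz coupling.

Step 10
Reactants: 7 spiro-epoxide (3,4-acetonide; 5-O-TBDPS); 14 [(11Z)-15-phenylpentadec-11-en-1-yl]magnesium bromide
Product: 15 chain-bearing tertiary alcohol (3,4-acetonide; 5-O-TBDPS)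
Conditions: CuI (10 mol%), THF, −30 °C → 0 °C, slow addition of 14 (1.5 equiv); aq. NH4Cl
Reagents that add atoms: none
Why: CuI and 14 form a magnesium dialkylcuprate of monovalent copper; with the epoxide oxygen coordinated to divalent magnesium, the cuprate attacks the epoxide CH2 from the rear (SN2), and the trivalent copper alkyl so formed reductively eliminates to the C1'–C2' bond, returning monovalent copper. The closest known reaction type is the copper-catalysed Grignard opening of terminal 2,2-disubstituted epoxides such as methylenecyclohexane oxides at the unsubstituted carbon. No ring closes and no stereocentre is formed; the tertiary C–O bond is untouched, so the carbinol centre is the inherited quinic acid C1. The step needs regioselectivity for the CH2 over the spiro carbon, which sterics secure because the spiro carbon is fully substituted and part of the ring. It also needs the soft cuprate, not the Lewis-acidic Grignard reagent, to open the ring, so that neither bromohydrin formation nor rearrangement to an aldehyde intervenes; catalytic CuI, low temperature and slow addition serve this. Acetonide, silyl ether, Z-alkene and arene are spectators.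

Step 11
Reactants: 15 chain-bearing tertiary alcohol (3,4-acetonide; 5-O-TBDPS)
Product: 16 triol (free tertiary 1-OH and cis-3,4-diol; 5-O-TBDPS)
Conditions: AcOH/H2O (4:1), 60 °C
Reagents that add atoms: none
Why: Acid-catalysed acetal hydrolysis; the tert-butyldiphenylsilyl ether withstands warm aqueous acetic acid, and the tertiary alcohol, flanked by oxygenated positions and not allylic, has no easy ionisation path.

Step 12
Reactants: 16 triol (free tertiary 1-OH and cis-3,4-diol; 5-O-TBDPS)
Product: 17 cyclic 3,4-thionocarbonate (free tertiary 1-OH; 5-O-TBDPS)
Conditions: 1,1'-thiocarbonyldiimidazole, toluene, 80 °C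
Reagents that add atoms: 1,1'-thiocarbonyldiimidazole, S=C(n1ccnc1)n1ccnc1
Why: Cyclic thionocarbonate formation; thioacylation of one secondary hydroxyl is followed by fast five-membered ring closure onto its cis neighbour, and the hindered tertiary hydroxyl does not compete.

Step 13
Reactants: 17 cyclic 3,4-thionocarbonate (free tertiary 1-OH; 5-O-TBDPS)
Product: 18 (1S,5R)-5-[(tert-butyldiphenylsilyl)oxy]-1-[(12Z)-16-phenylhexadec-12-en-1-yl]cyclohex-3-en-1-ol
Conditions: P(OMe)3, 110 °C
Reagents that add atoms: none
Why: Corey–Winter olefination; thiophilic attack of the phosphite on sulfur gives a 2-ylidene-1,3-dioxolane (or its phosphite ylide) that fragments by stereospecific syn cycloreversion with loss of CO2, which a cis-diol derivative on a six-membered ring can do readily.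

Step 14
Reactants: 18 (1S,5R)-5-[(tert-butyldiphenylsilyl)oxy]-1-[(12Z)-16-phenylhexadec-12-en-1-yl]cyclohex-3-en-1-ol
Product: 19 (1S,3R)-1-[(12Z)-16-phenylhexadec-12-en-1-yl]cyclohex-4-ene-1,3-diol (trans-diol)
Conditions: Bu4NF, THF, rt
Reagents that add atoms: none
Why: Fluoride-induced desilylation driven by Si–F bond formation; nothing else in the molecule responds to fluoride.

Step 15
Reactants: 19 (1S,3R)-1-[(12Z)-16-phenylhexadec-12-en-1-yl]cyclohex-4-ene-1,3-diol
Product: 20 (1S,5S)-5-hydroxy-5-[(12Z)-16-phenylhexadec-12-en-1-yl]cyclohex-2-en-1-yl 4-nitrobenzoate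
Conditions: 4-nitrobenzoic acid, PPh3, diisopropyl azodicarboxylate, THF, 0 °C → rt
Reagents that add atoms: 4-nitrobenzoic acid, OC(=O)c1ccc(cc1)[N+](=O)[O-]
Why: Mitsunobu reaction; the secondary allylic hydroxyl is activated as its alkoxyphosphonium ion and displaced by the carboxylate with SN2 inversion (carbinol centre R to S, trans- to cis-1,3), the acidic nucleophile favouring direct displacement, while the tertiary hydroxyl is not activated.

Step 16
Reactants: 20 (1S,5S)-5-hydroxy-5-[(12Z)-16-phenylhexadec-12-en-1-yl]cyclohex-2-en-1-yl 4-nitrobenzoate
Product: 21 (1S,3S)-1-[(12Z)-16-phenylhexadec-12-en-1-yl]cyclohex-4-ene-1,3-diol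
Conditions: K2CO3 (cat.), MeOH, 0 °C → rt
Reagents that add atoms: none
Why: Base-catalysed methanolysis (transesterification) of the electron-poor ester proceeds by acyl–oxygen cleavage, so the newly set C–O configuration is retained and the acid-sensitive allylic alcohol never meets acid.

## Compound list

1 | (−)-quinic acid, (1S,3R,4S,5R)-1,3,4,5-tetrahydroxycyclohexane-1-carboxylic acid | O[C@@]1(C(=O)O)C[C@@H](O)[C@@H](O)[C@H](O)C1 | starting material
2 | quinic acid 3,4-acetonide 1,5-lactone (isopropylidene on the cis-3,4-diol, γ-lactone from the carboxyl group to O5, free tertiary 1-OH) | O[C@]12C[C@H]3OC(C)(C)O[C@H]3[C@H](OC1=O)C2 | intermediate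
3 | methyl 3,4-O-isopropylidenequinate (1-OH and 5-OH free; quinic acid configuration) | O[C@@]1(C(=O)OC)C[C@H]2OC(C)(C)O[C@H]2[C@H](O)C1 | intermediate
4 | methyl 5-O-(tert-butyldiphenylsilyl)-3,4-O-isopropylidenequinate | O[C@@]1(C(=O)OC)C[C@H]2OC(C)(C)O[C@H]2[C@H](O[Si](c3ccccc3)(c3ccccc3)C(C)(C)C)C1 | intermediate
5 | 1-(hydroxymethyl) diol: quinic acid skeleton with CO2H reduced to CH2OH, tertiary 1-OH free, 3,4-acetonide, 5-O-TBDPS | O[C@@]1(CO)C[C@H]2OC(C)(C)O[C@H]2[C@H](O[Si](c3ccccc3)(c3ccccc3)C(C)(C)C)C1 | intermediate
6 | primary 4-methylbenzenesulfonate of 5 (tertiary 1-OH free) | O[C@@]1(COS(=O)(=O)c2ccc(C)cc2)C[C@H]2OC(C)(C)O[C@H]2[C@H](O[Si](c3ccccc3)(c3ccccc3)C(C)(C)C)C1 | intermediate (not isolated)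
7 | spiro-epoxide: oxirane made of quinic C1, O1 and the former carboxyl carbon; 3,4-acetonide; 5-O-TBDPS | C1O[C@]12C[C@H]3OC(C)(C)O[C@H]3[C@H](O[Si](c4ccccc4)(c4ccccc4)C(C)(C)C)C2 | intermediate
8 | 11-bromoundecan-1-ol | OCCCCCCCCCCCBr | starting material
9 | 11-bromoundecanal | O=CCCCCCCCCCCBr | intermediate
10 | (4-bromobutyl)benzene | BrCCCCc1ccccc1 | starting material
11 | triphenyl(4-phenylbutyl)phosphonium bromide | [Br-].c1ccc(cc1)CCCC[P+](c1ccccc1)(c1ccccc1)c1ccccc1 | intermediate
12 | triphenyl(4-phenylbutylidene)phosphorane (ylide) | c1ccc(cc1)CCCC=P(c1ccccc1)(c1ccccc1)c1ccccc1 | intermediate (not isolated)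
13 | (Z)-(15-bromopentadec-4-en-1-yl)benzene | BrCCCCCCCCCC/C=C\CCCc1ccccc1 | intermediate
14 | [(11Z)-15-phenylpentadec-11-en-1-yl]magnesium bromide | Br[Mg]CCCCCCCCCC/C=C\CCCc1ccccc1 | intermediate
15 | tertiary alcohol: quinic C1 bearing OH and the (12Z)-16-phenylhexadec-12-en-1-yl chain; 3,4-acetonide; 5-O-TBDPS | O[C@@]1(CCCCCCCCCCC/C=C\CCCc2ccccc2)C[C@H]3OC(C)(C)O[C@H]3[C@H](O[Si](c4ccccc4)(c4ccccc4)C(C)(C)C)C1 | intermediate
16 | triol: as 15 with the cis-3,4-diol free; 5-O-TBDPS | O[C@@]1(CCCCCCCCCCC/C=C\CCCc2ccccc2)C[C@@H](O)[C@@H](O)[C@H](O[Si](c4ccccc4)(c4ccccc4)C(C)(C)C)C1 | intermediate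
17 | cyclic 3,4-thionocarbonate of 16 | O[C@@]1(CCCCCCCCCCC/C=C\CCCc2ccccc2)C[C@H]3OC(=S)O[C@H]3[C@H](O[Si](c4ccccc4)(c4ccccc4)C(C)(C)C)C1 | intermediate
18 | (1S,5R)-5-[(tert-butyldiphenylsilyl)oxy]-1-[(12Z)-16-phenylhexadec-12-en-1-yl]cyclohex-3-en-1-ol | O[C@@]1(CCCCCCCCCCC/C=C\CCCc2ccccc2)CC=C[C@H](O[Si](c4ccccc4)(c4ccccc4)C(C)(C)C)C1 | intermediate
19 | (1S,3R)-1-[(12Z)-16-phenylhexadec-12-en-1-yl]cyclohex-4-ene-1,3-diol (trans-diol) | O[C@@]1(CCCCCCCCCCC/C=C\CCCc2ccccc2)CC=C[C@H](O)C1 | intermediate
20 | (1S,5S)-5-hydroxy-5-[(12Z)-16-phenylhexadec-12-en-1-yl]cyclohex-2-en-1-yl 4-nitrobenzoate | O[C@@]1(CCCCCCCCCCC/C=C\CCCc2ccccc2)CC=C[C@@H](OC(=O)c3ccc(cc3)[N+](=O)[O-])C1 | intermediate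
21 | (1S,3S)-1-[(12Z)-16-phenylhexadec-12-en-1-yl]cyclohex-4-ene-1,3-diol (cis-diol) | O[C@@H]1C=CC[C@@](O)(CCCCCCCCCCC/C=C\CCCc2ccccc2)C1 | target

## Step count and risks

Total: 16 steps. Longest linear sequence: 12 steps (steps 1–5 and 10–16, from quinic acid); the chain branch contributes steps 6–9.

**Step 10 (key step).** The epoxide CH2 is neopentyl-like, so substitution is slow. Lewis-acid-induced isomerisation of the 2,2-disubstituted epoxide to an aldehyde (followed by Grignard addition), or opening by bromide, can overtake it, while the Grignard reagent is lost to homocoupling.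
- Fallback, setting out from 13 and 7 and returning at 15: a sulfone carbanion forms the same C1'–C2' bond without a Lewis-acidic metal.
- Bromide 13 with PhSO2Na in DMF should give (Z)-[15-(phenylsulfonyl)pentadec-4-en-1-yl]benzene F1.
- Lithiation of F1 (n-BuLi, THF/DMPU, −78 °C → rt) and addition to 7 should give the γ-hydroxy sulfone F2, as a mixture of epimers at the sulfonyl carbon.
- Reductive desulfonylation with sodium amalgam Na(Hg) and Na2HPO4 in MeOH should give 15; the hydroxyl is γ to sulfur, so no Julia-type elimination is available.

**Step 11.** The acid needed to open the cis-fused dioxolane may also cause partial loss of the silyl ether, or the hydrolysis may stall under conditions mild enough to keep it.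
- Fallback, setting out from 15 and returning at 19: both protecting groups are removed on purpose (Bu4NF in THF, then 1 M HCl in THF/MeOH) to give the tetraol F3.
- One equivalent of 1,1'-thiocarbonyldiimidazole should select the cis-3,4-diol over the trans-4,5-diol, because only the cis-fused five-membered ring is unstrained, to give the 3,4-thionocarbonate with free 5-OH, F4.
- Corey–Winter fragmentation with P(OMe)3 should give 19 directly, which also saves the separate desilylation.

**Step 13.** Fragmentation of the thionocarbonate may be incomplete at a tolerable temperature, with the ylidene intermediate trapped by phosphite instead of losing CO2, and prolonged heating may stress the allylic silyl ether.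
- Fallback, setting out from 16 and returning at 18: an Eastwood-type deoxygenation through an amide acetal.
- N,N-dimethylformamide dimethyl acetal should convert 16 into the 2-(dimethylamino)-1,3-dioxolane F5.
- Quaternisation with MeI should give the trimethylammonium iodide F6, which on heating in toluene should undergo the same stereospecific syn fragmentation to 18.

**Step 15.** Displacement may occur with allylic transposition, or ionisation of the activated allylic carbinol may cause loss of stereochemical integrity or elimination to a diene.
- Fallback, setting out from 19 and returning at 21: oxidation and reagent-controlled reduction instead of substitution.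
- MnO2 in CH2Cl2 should oxidise only the allylic hydroxyl, to (5S)-5-hydroxy-5-[(12Z)-16-phenylhexadec-12-en-1-yl]cyclohex-2-en-1-one F7.
- Corey–Bakshi–Shibata reduction with (R)-2-methyl-CBS-oxazaborolidine and catecholborane at −78 °C, with the alkene side as the large group, should deliver the (S)-carbinol and give 21 directly.
- A substrate-controlled hydride is not used, because axial delivery would be expected to return the trans-diol.

## Further compounds

F1 | step 10 | (Z)-[15-(phenylsulfonyl)pentadec-4-en-1-yl]benzene | O=S(=O)(c1ccccc1)CCCCCCCCCC/C=C\CCCc1ccccc1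
F2 | step 10 | γ-hydroxy sulfone: 15 carrying a phenylsulfonyl group on chain carbon C2' (epimer mixture at C2') | O[C@@]1(CC(S(=O)(=O)c2ccccc2)CCCCCCCCC/C=C\CCCc2ccccc2)C[C@H]3OC(C)(C)O[C@H]3[C@H](O[Si](c4ccccc4)(c4ccccc4)C(C)(C)C)C1
F3 | step 11 | tetraol: 1-[(12Z)-16-phenylhexadec-12-en-1-yl]cyclohexane-1,3,4,5-tetrol with quinic acid configuration | O[C@@]1(CCCCCCCCCCC/C=C\CCCc2ccccc2)C[C@@H](O)[C@@H](O)[C@H](O)C1
F4 | step 11 | cyclic 3,4-thionocarbonate of F3 (1-OH and 5-OH free) | O[C@@]1(CCCCCCCCCCC/C=C\CCCc2ccccc2)C[C@H]3OC(=S)O[C@H]3[C@H](O)C1
F5 | step 13 | 2-(dimethylamino)-1,3-dioxolane on O3/O4 of 16 (acetal carbon unassigned) | O[C@@]1(CCCCCCCCCCC/C=C\CCCc2ccccc2)C[C@H]3OC(N(C)C)O[C@H]3[C@H](O[Si](c4ccccc4)(c4ccccc4)C(C)(C)C)C1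
F6 | step 13 | trimethylammonium iodide of F5 | O[C@@]1(CCCCCCCCCCC/C=C\CCCc2ccccc2)C[C@H]3OC([N+](C)(C)C)O[C@H]3[C@H](O[Si](c4ccccc4)(c4ccccc4)C(C)(C)C)C1.[I-]
F7 | step 15 | (5S)-5-hydroxy-5-[(12Z)-16-phenylhexadec-12-en-1-yl]cyclohex-2-en-1-one | O[C@@]1(CCCCCCCCCCC/C=C\CCCc2ccccc2)CC=CC(=O)C1
A1 | alternative 1 | buta-1,3-diene | C=CC=C
A2 | alternative 1 | 2-bromoacrolein | C=C(Br)C=O
A3 | alternative 1 | (R)-1-bromocyclohex-3-ene-1-carbaldehyde | O=C[C@]1(Br)CC=CCC1
A4 | alternative 2 | acyclic β-(4-methoxybenzyloxy) ketone with a 1-(trimethylsilyl)allyl group on the carbinol carbon (silyl-bearing carbon unassigned) | COc1ccc(CO[C@H](C([Si](C)(C)C)C=C)CC(=O)CCCCCCCCCCC/C=C\CCCc2ccccc2)cc1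
A5 | alternative 2 | C1 4-methoxybenzyl ether of the target | COc1ccc(CO[C@@H]2C=CC[C@@](O)(CCCCCCCCCCC/C=C\CCCc3ccccc3)C2)cc1
A6 | alternative 3 | 3-[(12Z)-16-phenylhexadec-12-en-1-yl]cyclohex-2-en-1-one | O=C1CCCC(CCCCCCCCCCC/C=C\CCCc2ccccc2)=C1
A7 | alternative 3 | 3-[(12Z)-16-phenylhexadec-12-en-1-yl]-3-(pinacolatoboryl)cyclohexan-1-one | O=C1CCC[C@@](B2OC(C)(C)C(C)(C)O2)(CCCCCCCCCCC/C=C\CCCc3ccccc3)C1
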